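**Retrosynthetic overview**
1. The C2 acetate is put on last, from a C2 silyl ether. Before that, the seven-membered ring B is opened at C8=C9 (ring-closing metathesis).
2. The C6–O anisate comes from acylation of a 1,3-diol. The C4 carbinol comes from isopropyl addition to a cyclopentanone, and C5–C6 from an anti-selective boron aldol with 3-methylbut-3-enal.
3. The C1 quaternary centre comes from methylcuprate addition to a 3-allyl-4-silyloxycyclopentenone, anti to the C2–O bond. The allyl group enters by Stork–Danheiser transposition.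
4. Key disconnection: the C2–O bond. It is made first, by catalytic enantioselective oxygen-atom transfer to the silyloxydiene of 3-ethoxycyclopentenone. It is the only external source of chirality and relays to C1, C5, C6 and C4.
5. Ring order: five-membered ring A is purchased; ring B is closed in the penultimate step.

Assumption: positions use daucane numbering (C1 quaternary fusion carbon, C2 acetoxy carbon, C4 isopropyl carbinol, C5 fusion CH, C6 anisoyloxy carbon, C8=C9 ring alkene; α = face opposite the C1 methyl); the (R,R)-complex in step 1 is taken to give the (S)-product by analogy with indene, and the equally available antipode is used if the sense is reversed.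

**Step 1**
Reactants: 1 3-ethoxycyclopent-2-en-1-one
Product: 4 (5S)-5-(tert-butyldimethylsilyloxy)-3-ethoxycyclopent-2-en-1-one, via lithium dienolate 2 (not isolated), via silyloxydiene 3 (not isolated)
Conditions: LiN(iPr)2, THF, −78 °C; TBSOTf, −78 °C; cold pentane extraction, kept ≤ −20 °C; (R,R)-(salen)MnCl 5 mol % [salen = N,N'-bis(3,5-di-tert-butylsalicylidene)cyclohexane-1,2-diamine dianion], 4-phenylpyridine N-oxide 20 mol %, PhIO, CH2Cl2, −30 °C
Reagents that add atoms: tert-butyldimethylsilyl triflate CC(C)(C)[Si](C)(C)OS(=O)(=O)C(F)(F)F; iodosylbenzene O=Ic1ccccc1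
Why: Proposed new method: kinetic deprotonation and O-silylation give the cross-conjugated 2-silyloxycyclopentadiene 3, a cyclic, conjugated, trisubstituted enol ether of the type that pentavalent oxomanganese salen species recognise best, so side-on oxygen-atom transfer to the silyl enol ether C=C bond forms the future C2–O bond in the enantio-determining step (the other carbon becomes the carbonyl, so stepwise radical collapse cannot erode ee), and the silyloxy-oxirane opens with a 1,4 oxygen-to-oxygen silyl shift to give the already protected (S)-α′-silyloxy enone; the closest known reaction types are the (salen)MnCl-catalysed asymmetric Rubottom oxidation of aryl-conjugated silyl enol ethers and the Jacobsen epoxidation of cyclic conjugated olefins, neither shown on vinylogous-ester-derived silyloxydienes or with retention of the silyl group.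

**Step 2**
Reactants: 4 (5S)-5-(tert-butyldimethylsilyloxy)-3-ethoxycyclopent-2-en-1-one
Product: 6 (4S)-4-(tert-butyldimethylsilyloxy)-3-(prop-2-en-1-yl)cyclopent-2-en-1-one, via tertiary allylic alcohol 5 (not isolated)
Conditions: CH2=CHCH2MgBr, Et2O/THF, −78 → 0 °C; then 1 M HCl, THF, 0 °C
Reagents that add atoms: allylmagnesium bromide C=CC[Mg]Br; water O
Why: Stork–Danheiser transposition: fast 1,2-addition of the allyl Grignard reagent to the vinylogous ester carbonyl, then acid-induced ionisation and enol ether hydrolysis, moves the carbonyl to the former C–OEt carbon and leaves the silyloxy stereocentre untouched, now γ to the new enone.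

**Step 3**
Reactants: 6 (4S)-4-(tert-butyldimethylsilyloxy)-3-(prop-2-en-1-yl)cyclopent-2-en-1-one
Product: 7 (3R,4S)-3-allyl-4-(tert-butyldimethylsilyloxy)-3-methyl-1-(trimethylsilyloxy)cyclopent-1-ene
Conditions: Me2CuLi (from MeLi, CuI), TMSCl, Et2O/THF, −78 → −30 °C
Reagents that add atoms: lithium dimethylcuprate [Li+].C[Cu-]C; chlorotrimethylsilane C[Si](C)(C)Cl
Why: Chlorosilane-accelerated Gilman cuprate conjugate addition: methyl attacks the β-carbon anti to the adjacent bulky silyloxy group, which sets the C1 quaternary centre (methyl β, allyl α), and in situ silylation locks the regiodefined C4=C5 enolate.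

**Step 4**
Reactants: 8 3-methylbut-3-en-1-ol
Product: 9 3-methylbut-3-enal
Conditions: Dess–Martin periodinane, CH2Cl2, 0 °C → rt; filtered through silica, used as a solution
Reagents that add atoms: none
Why: Dess–Martin oxidation is fast and free of base, so the β,γ-unsaturated aldehyde forms without migration of the double bond into conjugation; no stereocentre is involved.

**Step 5**
Reactants: 7 (3R,4S)-3-allyl-4-(tert-butyldimethylsilyloxy)-3-methyl-1-(trimethylsilyloxy)cyclopent-1-ene; 9 3-methylbut-3-enal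
Product: 12 (2S,3R,4S)-3-allyl-4-(tert-butyldimethylsilyloxy)-2-[(1S)-1-hydroxy-3-methylbut-3-en-1-yl]-3-methylcyclopentan-1-one, via dibutylboron enolate 10 (not isolated), via boron aldolate 11 (not isolated)
Conditions: Bu2BOTf, CH2Cl2, 0 °C → rt, TMSOTf removed in vacuo; 9 (1.5 equiv), CH2Cl2, −78 → −20 °C; H2O2, MeOH, pH 7 buffer, 0 °C
Reagents that add atoms: none
Why: Silicon-to-boron exchange gives the ring-locked (E)-boron enolate regiospecifically, and its Zimmerman–Traxler chair aldol delivers the anti adduct (C6 S), with the aldehyde approaching C5 from the β face, opposite the allyl group on C1 and the silyloxy group on C2 (C5 S).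

**Step 6**
Reactants: 12 (2S,3R,4S)-3-allyl-4-(tert-butyldimethylsilyloxy)-2-[(1S)-1-hydroxy-3-methylbut-3-en-1-yl]-3-methylcyclopentan-1-one
Product: 13 (1R,2S,3R,4S)-3-allyl-4-(tert-butyldimethylsilyloxy)-2-[(1S)-1-hydroxy-3-methylbut-3-en-1-yl]-3-methyl-1-(propan-2-yl)cyclopentan-1-ol
Conditions: LaCl3·2LiCl (1.1 equiv), THF, rt; iPrMgCl (3.5 equiv), −78 → −20 °C
Reagents that add atoms: isopropylmagnesium chloride CC(C)[Mg]Cl
Why: Lanthanide-assisted Grignard 1,2-addition suppresses enolisation and β-hydride reduction, and isopropyl adds to the chelated β-alkoxido ketone from the α face, anti to the branched C5 side chain, giving the 4β tertiary alcohol (C4 R).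

**Step 7**
Reactants: 13 (1R,2S,3R,4S)-3-allyl-4-(tert-butyldimethylsilyloxy)-2-[(1S)-1-hydroxy-3-methylbut-3-en-1-yl]-3-methyl-1-(propan-2-yl)cyclopentan-1-ol
Product: 14 (1S)-1-[(1S,2R,3S,5R)-2-allyl-3-(tert-butyldimethylsilyloxy)-5-hydroxy-2-methyl-5-(propan-2-yl)cyclopentyl]-3-methylbut-3-en-1-yl 4-methoxybenzoate
Conditions: 4-MeOC6H4COCl, Et3N, DMAP (cat.), CH2Cl2, 0 → 40 °C
Reagents that add atoms: 4-methoxybenzoyl chloride COc1ccc(C(=O)Cl)cc1
Why: DMAP-catalysed acylation (nucleophilic catalysis) discriminates between the secondary C6 hydroxyl and the tertiary C4 hydroxyl flanked by isopropyl, so the anisate forms at O6 with retention at C6.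

**Step 8**
Reactants: 14 (1S)-1-[(1S,2R,3S,5R)-2-allyl-3-(tert-butyldimethylsilyloxy)-5-hydroxy-2-methyl-5-(propan-2-yl)cyclopentyl]-3-methylbut-3-en-1-yl 4-methoxybenzoate
Product: 15 (1S,3R,3aS,4S,8aR)-1-(tert-butyldimethylsilyloxy)-3-hydroxy-6,8a-dimethyl-3-(propan-2-yl)-1,2,3,3a,4,5,8,8a-octahydroazulen-4-yl 4-methoxybenzoate
Conditions: second-generation Grubbs catalyst (H2IMes)(PCy3)Cl2Ru=CHPh 5 mol %, CH2Cl2 (2 mM), reflux
Reagents that add atoms: none
Why: Ring-closing metathesis initiates at the monosubstituted allyl group and closes onto the only other alkene, the 1,1-disubstituted one, giving the trisubstituted C8=C9 bond; the trans side chains on a fully sp3 cyclopentane bearing a quaternary carbon are pre-organised for the trans-fused ring B, and loss of ethene drives the reaction.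

**Step 9**
Reactants: 15 (1S,3R,3aS,4S,8aR)-1-(tert-butyldimethylsilyloxy)-3-hydroxy-6,8a-dimethyl-3-(propan-2-yl)-1,2,3,3a,4,5,8,8a-octahydroazulen-4-yl 4-methoxybenzoate
Product: 17 (1S,3R,3aS,4S,8aR)-1-acetoxy-3-hydroxy-6,8a-dimethyl-3-(propan-2-yl)-1,2,3,3a,4,5,8,8a-octahydroazulen-4-yl 4-methoxybenzoate (CNP0171090.1), via free C2 alcohol 16 (not isolated)
Conditions: Bu4NF, THF, 0 → 40 °C; then Ac2O, Et3N, DMAP (cat.), rt
Reagents that add atoms: acetic anhydride CC(=O)OC(C)=O
Why: Fluoride desilylation followed by DMAP-catalysed acetylation in the same flask esterifies only the secondary C2 hydroxyl, because the hindered tertiary C4 hydroxyl is inert, and no stereocentre is touched.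

**Compound list**
1 | 3-ethoxycyclopent-2-en-1-one | CCOC1=CC(=O)CC1 | starting material
2 | lithium 4-ethoxycyclopenta-1,3-dien-2-olate (kinetic cross-conjugated dienolate) | [Li+].CCOC1=CC([O-])=CC1 | intermediate
3 | tert-butyl[(4-ethoxycyclopenta-1,3-dien-2-yl)oxy]dimethylsilane | CCOC1=CC(O[Si](C)(C)C(C)(C)C)=CC1 | intermediate
4 | (5S)-5-(tert-butyldimethylsilyloxy)-3-ethoxycyclopent-2-en-1-one | CCOC1=CC(=O)[C@@H](O[Si](C)(C)C(C)(C)C)C1 | intermediate
5 | (5S)-1-allyl-5-(tert-butyldimethylsilyloxy)-3-ethoxycyclopent-2-en-1-ol (mixture of carbinol epimers) | CCOC1=CC(O)(CC=C)[C@@H](O[Si](C)(C)C(C)(C)C)C1 | intermediate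
6 | (4S)-4-(tert-butyldimethylsilyloxy)-3-(prop-2-en-1-yl)cyclopent-2-en-1-one | O=C1C=C(CC=C)[C@@H](O[Si](C)(C)C(C)(C)C)C1 | intermediate
7 | (3R,4S)-3-allyl-4-(tert-butyldimethylsilyloxy)-3-methyl-1-(trimethylsilyloxy)cyclopent-1-ene | C[Si](C)(C)OC1=C[C@@](C)(CC=C)[C@@H](O[Si](C)(C)C(C)(C)C)C1 | intermediate
8 | 3-methylbut-3-en-1-ol | CC(=C)CCO | starting material
9 | 3-methylbut-3-enal | CC(=C)CC=O | intermediate
10 | (3R,4S)-3-allyl-4-(tert-butyldimethylsilyloxy)-1-(dibutylboryloxy)-3-methylcyclopent-1-ene | CCCCB(CCCC)OC1=C[C@@](C)(CC=C)[C@@H](O[Si](C)(C)C(C)(C)C)C1 | intermediate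
11 | O-dibutylboryl aldolate of 12 | O=C1C[C@H](O[Si](C)(C)C(C)(C)C)[C@](C)(CC=C)[C@H]1[C@@H](OB(CCCC)CCCC)CC(C)=C | intermediate
12 | (2S,3R,4S)-3-allyl-4-(tert-butyldimethylsilyloxy)-2-[(1S)-1-hydroxy-3-methylbut-3-en-1-yl]-3-methylcyclopentan-1-one | O=C1C[C@H](O[Si](C)(C)C(C)(C)C)[C@](C)(CC=C)[C@H]1[C@@H](O)CC(C)=C | intermediate
13 | (1R,2S,3R,4S)-3-allyl-4-(tert-butyldimethylsilyloxy)-2-[(1S)-1-hydroxy-3-methylbut-3-en-1-yl]-3-methyl-1-(propan-2-yl)cyclopentan-1-ol | CC(C)[C@]1(O)C[C@H](O[Si](C)(C)C(C)(C)C)[C@](C)(CC=C)[C@H]1[C@@H](O)CC(C)=C | intermediate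
14 | (1S)-1-[(1S,2R,3S,5R)-2-allyl-3-(tert-butyldimethylsilyloxy)-5-hydroxy-2-methyl-5-(propan-2-yl)cyclopentyl]-3-methylbut-3-en-1-yl 4-methoxybenzoate | CC(C)[C@]1(O)C[C@H](O[Si](C)(C)C(C)(C)C)[C@](C)(CC=C)[C@H]1[C@@H](OC(=O)c2ccc(OC)cc2)CC(C)=C | intermediate
15 | (1S,3R,3aS,4S,8aR)-1-(tert-butyldimethylsilyloxy)-3-hydroxy-6,8a-dimethyl-3-(propan-2-yl)-1,2,3,3a,4,5,8,8a-octahydroazulen-4-yl 4-methoxybenzoate | COc1ccc(C(=O)O[C@H]2CC(C)=CC[C@@]3(C)[C@@H](O[Si](C)(C)C(C)(C)C)C[C@@](O)(C(C)C)[C@H]23)cc1 | intermediate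
16 | (1S,3R,3aS,4S,8aR)-1,3-dihydroxy-6,8a-dimethyl-3-(propan-2-yl)-1,2,3,3a,4,5,8,8a-octahydroazulen-4-yl 4-methoxybenzoate | COc1ccc(C(=O)O[C@H]2CC(C)=CC[C@@]3(C)[C@@H](O)C[C@@](O)(C(C)C)[C@H]23)cc1 | intermediate
17 | (1S,3R,3aS,4S,8aR)-1-acetoxy-3-hydroxy-6,8a-dimethyl-3-(propan-2-yl)-1,2,3,3a,4,5,8,8a-octahydroazulen-4-yl 4-methoxybenzoate | COc1ccc(C(=O)O[C@H]2CC(C)=CC[C@@]3(C)[C@@H](OC(C)=O)C[C@@](O)(C(C)C)[C@H]23)cc1 | target

**Counts**
- Total step count: 9.
- Longest linear sequence: 8 (steps 1, 2, 3, 5, 6, 7, 8, 9).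
- Stereocentres: C2 is set in step 1, C1 in step 3, C5 and C6 in step 5, and C4 in step 6. None is epimerisable after step 6.

**Three steps most likely to fail**

*Step 1 (the proposed new step).*
- Risks: a 1,5-hydrogen shift of 3 to the regioisomeric diene would lead to the 4-silyloxy isomer. Diels–Alder dimerisation of 3 and insufficient ee are further risks.
- Fallback (known chemistry), from 1 back to 4: α′-acetoxylation of 1 with Mn(OAc)3 in refluxing benzene gives racemic 5-acetoxy-3-ethoxycyclopent-2-en-1-one F1. Lipase-catalysed hydrolysis (Candida antarctica lipase B, pH 7 buffer/toluene), stopped just past half conversion, leaves the (S)-acetate F2. It converts the fast-reacting enantiomer into the (R)-alcohol F3, which is removed by chromatography. Brief methanolysis of F2 (K2CO3, MeOH, −10 °C) gives the (S)-alcohol F4, and TBSCl/imidazole in DMF returns 4.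

*Step 5.*
- Risks: aldehyde 9 may enolise or isomerise to the conjugated aldehyde. Face selectivity at C5, next to the quaternary carbon, may be only moderate.
- Fallback, from 7 back to 13 (bypassing 9 and 12): the C6–C7 bond is made instead of C5–C6. MeLi in THF converts 7 into the lithium enolate F5, and gaseous formaldehyde traps it as the hydroxymethyl ketone F6. Addition of iPrMgCl with LaCl3·2LiCl gives the diol F7. TEMPO/PhI(OAc)2 oxidises only the primary alcohol, giving the β-hydroxy aldehyde F8. 2-Methylallylmagnesium chloride with MgBr2·OEt2 then adds to the magnesium chelate of the C4 alkoxide and the aldehyde from its open outer face, which gives the (S)-carbinol 13.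

*Step 6.*
- Risks: enolisation toward C3 with loss of silanolate, retro-aldol cleavage, or β-hydride reduction at a ketone hindered on both faces.
- Fallback, from 12 back to 15: ring B is closed first and a smaller sp2 nucleophile is used. Ring-closing metathesis of 12 with (H2IMes)(PCy3)Cl2Ru=CHPh gives the bicyclic hydroxy ketone F9. CH2=C(CH3)MgBr/CeCl3 adds from the α face to give the isopropenyl carbinol F10. RhCl(PPh3)3/H2 saturates only the 1,1-disubstituted olefin, giving the isopropyl diol F11. Acylation with 4-methoxybenzoyl chloride/DMAP at the secondary hydroxyl gives 15.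

**Further compounds**
F1 | step 1 | rac-5-acetoxy-3-ethoxycyclopent-2-en-1-one | CCOC1=CC(=O)C(OC(C)=O)C1
F2 | step 1 | (5S)-5-acetoxy-3-ethoxycyclopent-2-en-1-one | CCOC1=CC(=O)[C@@H](OC(C)=O)C1
F3 | step 1 | (5R)-3-ethoxy-5-hydroxycyclopent-2-en-1-one | CCOC1=CC(=O)[C@H](O)C1
F4 | step 1 | (5S)-3-ethoxy-5-hydroxycyclopent-2-en-1-one | CCOC1=CC(=O)[C@@H](O)C1
F5 | step 5 | lithium (3R,4S)-3-allyl-4-(tert-butyldimethylsilyloxy)-3-methylcyclopent-1-en-1-olate | [Li+].[O-]C1=C[C@@](C)(CC=C)[C@@H](O[Si](C)(C)C(C)(C)C)C1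
F6 | step 5 | (2S,3R,4S)-3-allyl-4-(tert-butyldimethylsilyloxy)-2-(hydroxymethyl)-3-methylcyclopentan-1-one | O=C1C[C@H](O[Si](C)(C)C(C)(C)C)[C@](C)(CC=C)[C@H]1CO
F7 | step 5 | (1R,2S,3R,4S)-3-allyl-4-(tert-butyldimethylsilyloxy)-2-(hydroxymethyl)-3-methyl-1-(propan-2-yl)cyclopentan-1-ol | CC(C)[C@]1(O)C[C@H](O[Si](C)(C)C(C)(C)C)[C@](C)(CC=C)[C@H]1CO
F8 | step 5 | (1R,2R,3S,5R)-2-allyl-3-(tert-butyldimethylsilyloxy)-5-hydroxy-2-methyl-5-(propan-2-yl)cyclopentane-1-carbaldehyde | CC(C)[C@]1(O)C[C@H](O[Si](C)(C)C(C)(C)C)[C@](C)(CC=C)[C@H]1C=O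
F9 | step 6 | (1S,3aS,4S,8aR)-1-(tert-butyldimethylsilyloxy)-4-hydroxy-6,8a-dimethyl-1,3a,4,5,8,8a-hexahydroazulen-3(2H)-one | O[C@H]1CC(C)=CC[C@@]2(C)[C@@H](O[Si](C)(C)C(C)(C)C)CC(=O)[C@H]12
F10 | step 6 | (1S,3S,3aS,4S,8aR)-1-(tert-butyldimethylsilyloxy)-6,8a-dimethyl-3-(prop-1-en-2-yl)-1,2,3,3a,4,5,8,8a-octahydroazulene-3,4-diol | O[C@H]1CC(C)=CC[C@@]2(C)[C@@H](O[Si](C)(C)C(C)(C)C)C[C@@](O)(C(C)=C)[C@H]12
F11 | step 6 | (1S,3R,3aS,4S,8aR)-1-(tert-butyldimethylsilyloxy)-6,8a-dimethyl-3-(propan-2-yl)-1,2,3,3a,4,5,8,8a-octahydroazulene-3,4-diol | O[C@H]1CC(C)=CC[C@@]2(C)[C@@H](O[Si](C)(C)C(C)(C)C)C[C@@](O)(C(C)C)[C@H]12
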